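**Retrosynthetic overview**

1. The target is read as epiafzelechin-(4β→8)-catechin. The interflavan bond C4(upper)–C8(lower) is cut last: Friedel–Crafts attack of tetra-O-benzyl-(+)-catechin on the C4 cation of a 4β-alkoxy tri-O-benzyl-epiafzelechin, the C4 oxygen coming from DDQ oxidation.
2. The 2,3-cis C2/C3 pair of the upper unit comes from a racemic, C2-labile flavan-3-one by asymmetric transfer hydrogenation with dynamic kinetic resolution.
3. The flavan-3-one comes from a 3-nitro-2H-chromene; the nitro group on C3 is a temporary activating group and the latent C3 oxygen (conjugate reduction, then Nef).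
4. Ring C (upper pyran) is closed at C3–C4 by the Henry step of a domino oxa-Michael/Henry/dehydration between a ring A salicylaldehyde and a ring B β-nitrostyrene. The enabling feature: on ring A the ether oxygen O1 (on C8a) and the benzylic carbon C4 (on C4a) are ortho, and C3 lies between aryl-bearing C2 and C4, so a nitro group on C3 lets it close onto a C4 formyl group.
5. Ring order: rings A and B and the whole lower unit are bought (arenes, (+)-catechin); ring C is the only ring built.

Key step: step 3

Assumption (target): the SMILES is taken as drawn, upper unit (2R,3R,4R) with 2,3-cis-3,4-trans substituents, lower unit (2R,3S).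
Assumption (step 6): the (R,R)-configured catalyst is taken to reduce the (2R)-ketone, with ring A/C4 in the arene pocket; this sense is not secured by precedent, and the mirror-image complex would be used if it proves opposite.

**Route**

Step 1
Reactants: 1 2,4,6-trihydroxybenzaldehyde
Product: 2 4,6-bis(benzyloxy)-2-hydroxybenzaldehyde
Conditions: BnBr (2.1 equiv), K2CO3, DMF, 0 °C to rt
Reagents that add atoms: benzyl bromide, BrCc1ccccc1
Why: Williamson etherification; the hydroxyl para to the formyl group and one ortho hydroxyl should be alkylated, while the remaining ortho hydroxyl, deactivated by its hydrogen bond to the aldehyde, should stay free.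

Step 2
Reactants: 3 4-(benzyloxy)benzaldehyde; 4 nitromethane
Product: 5 (E)-1-(benzyloxy)-4-(2-nitroethenyl)benzene
Conditions: MeNO2 (5 equiv), NH4OAc, AcOH, 100 °C
Reagents that add atoms: none
Why: Henry (nitro-aldol) condensation with in situ dehydration should give the conjugated nitroalkene as the thermodynamically favoured E isomer.

Step 3
Reactants: 2 4,6-bis(benzyloxy)-2-hydroxybenzaldehyde; 5 (E)-1-(benzyloxy)-4-(2-nitroethenyl)benzene
Product: 8 5,7-bis(benzyloxy)-2-[4-(benzyloxy)phenyl]-3-nitro-2H-chromene (racemic), via oxa-Michael nitronate adduct 6 (not isolated), via nitro-aldol adduct 7 (not isolated)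
Conditions: DABCO (1 equiv), MeCN, 4 Å MS, 70 °C
Reagents that add atoms: none
Why: DABCO deprotonates the phenol of 2, the phenoxide adds to the β-carbon of nitroalkene 5 (oxa-Michael, O1–C2), and the nitronate carbon C3 then attacks the ortho formyl carbon C4 in an intramolecular Henry reaction that closes ring C, after which E1cB loss of water gives the 3-nitro-2H-chromene; this is the known domino oxa-Michael/Henry/dehydration of salicylaldehydes with β-nitrostyrenes. Ring C is closed in the 6-(enolexo)-exo-trig mode, the nitronate carbon adding to a C=O that is exocyclic to the new ring. The only stereocentre kept in 8 is C2; it is formed racemic on purpose, because it becomes epimerisable in ketone 11 and is set in step 6, and the C3/C4 centres of aldol 7 are erased by the dehydration. The step needs O-alkylation of the phenoxide and ring closure to win over retro-oxa-Michael cleavage. The ortho placement of O1 and the formyl group on ring A makes the Henry closure intramolecular, and the dehydration to a nitroalkene conjugated with the electron-rich ring A should make it irreversible.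

Step 4
Reactants: 8 5,7-bis(benzyloxy)-2-[4-(benzyloxy)phenyl]-3-nitro-2H-chromene
Product: 9 5,7-bis(benzyloxy)-2-[4-(benzyloxy)phenyl]-3-nitrochromane (racemic, mixture of cis and trans isomers)
Conditions: NaBH4, THF/MeOH (10:1), 0 °C
Reagents that add atoms: none
Why: Conjugate hydride reduction of the nitroalkene; the mixture of C3 epimers is of no consequence because C3 becomes sp2 again in step 5.

Step 5
Reactants: 9 5,7-bis(benzyloxy)-2-[4-(benzyloxy)phenyl]-3-nitrochromane
Product: 11 5,7-bis(benzyloxy)-2-[4-(benzyloxy)phenyl]chroman-3-one (racemic), via sodium nitronate 10 (not isolated)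
Conditions: NaOMe, MeOH/THF, 0 °C; then aq. TiCl3, NH4OAc buffer, 0 °C to rt, degassed
Reagents that add atoms: water, O
Why: Reductive Nef reaction: the nitronate is reduced by TiCl3 to the N-unsubstituted imine, which should hydrolyse at buffered pH to the ketone; benzyl ethers are inert and the now epimerisable C2 centre needs no control.

Step 6
Reactants: 11 5,7-bis(benzyloxy)-2-[4-(benzyloxy)phenyl]chroman-3-one
Product: 12 (2R,3R)-5,7-bis(benzyloxy)-2-[4-(benzyloxy)phenyl]chroman-3-ol (5,7,4'-tri-O-benzyl-epiafzelechin)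
Conditions: RuCl[(R,R)-TsDPEN](p-cymene) (2 mol %), HCO2H/Et3N (1:1), EtOAc, 35 °C, degassed
Reagents that add atoms: none
Why: Noyori–Ikariya asymmetric transfer hydrogenation with dynamic kinetic resolution: C2 racemises through the enol under the amine base, the chiral Ru–H complex reduces the (2R)-ketone faster, and hydride enters the C3 face anti to the C2 aryl group, which should set C2 (R) and C3 (R) in the 2,3-cis relationship.

Step 7
Reactants: 12 (2R,3R)-5,7-bis(benzyloxy)-2-[4-(benzyloxy)phenyl]chroman-3-ol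
Product: 13 (2R,3R,4S)-5,7-bis(benzyloxy)-2-[4-(benzyloxy)phenyl]-4-(2-ethoxyethoxy)chroman-3-ol (4β-ether, 3,4-trans)
Conditions: DDQ (2 equiv), 2-ethoxyethanol (5 equiv), CH2Cl2, rt
Reagents that add atoms: 2-ethoxyethanol, CCOCCO
Why: Benzylic oxidative etherification: DDQ abstracts hydride from C4 (activated by the 5- and 7-oxygens of ring A) and the resulting cation is trapped by the alcohol on the face anti to the axial 3-OH and the 2-aryl group, which should give the 4β ether.

Step 8
Reactants: 14 (+)-catechin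
Product: 15 (2R,3S)-5,7-bis(benzyloxy)-2-[3,4-bis(benzyloxy)phenyl]chroman-3-ol (5,7,3',4'-tetra-O-benzyl-(+)-catechin)
Conditions: BnBr (4.2 equiv), K2CO3, DMF, 0 °C to rt
Reagents that add atoms: benzyl bromide, BrCc1ccccc1
Why: Williamson etherification; under carbonate conditions the four phenoxides are far more nucleophilic than the secondary 3-OH, which should stay free, and C2 and C3 are untouched.

Step 9
Reactants: 13 (2R,3R,4S)-5,7-bis(benzyloxy)-2-[4-(benzyloxy)phenyl]-4-(2-ethoxyethoxy)chroman-3-ol; 15 5,7,3',4'-tetra-O-benzyl-(+)-catechin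
Product: 16 5,7,4'-tri-O-benzyl-epiafzelechin-(4β→8)-5,7,3',4'-tetra-O-benzylcatechin (hepta-O-benzyl ether of the target)
Conditions: TMSOTf (cat.), 15 (4 equiv), CH2Cl2, −78 °C
Reagents that add atoms: none
Why: Lewis-acid ionisation of the C4 ether regenerates the C4 cation, which C8 of 15 attacks in a Friedel–Crafts alkylation from the β face, anti to the pseudoaxial 3-OH and the 2-aryl group, which should set C4 (R, 3,4-trans); the benzylated catechin reacts at C8 in preference to C6, and its excess suppresses self-condensation of 13.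

Step 10
Reactants: 16 hepta-O-benzyl ether of the target
Product: 17 gambiriin C (target)
Conditions: H2 (1 atm), Pd(OH)2/C, THF/MeOH/H2O, rt
Reagents that add atoms: none
Why: Hydrogenolysis of the seven benzyl ethers under neutral conditions should leave the acid-labile interflavan bond and the benzylic C2–O1 bonds intact.

**Compound list**

1 | 2,4,6-trihydroxybenzaldehyde | O=Cc1c(O)cc(O)cc1O | starting material
2 | 4,6-bis(benzyloxy)-2-hydroxybenzaldehyde | O=Cc1c(O)cc(OCc2ccccc2)cc1OCc1ccccc1 | intermediate
3 | 4-(benzyloxy)benzaldehyde | O=Cc1ccc(OCc2ccccc2)cc1 | starting material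
4 | nitromethane | C[N+](=O)[O-] | starting material
5 | (E)-1-(benzyloxy)-4-(2-nitroethenyl)benzene | [O-][N+](=O)/C=C/c1ccc(OCc2ccccc2)cc1 | intermediate
6 | 4,6-bis(benzyloxy)-2-{1-[4-(benzyloxy)phenyl]-2-nitroethoxy}benzaldehyde (racemic oxa-Michael adduct, present as its nitronate) | O=Cc1c(OC(C[N+](=O)[O-])c2ccc(OCc3ccccc3)cc2)cc(OCc2ccccc2)cc1OCc1ccccc1 | intermediate
7 | 5,7-bis(benzyloxy)-2-[4-(benzyloxy)phenyl]-3-nitrochroman-4-ol (nitro-aldol adduct, mixture of stereoisomers) | OC1c2c(OCc3ccccc3)cc(OCc3ccccc3)cc2OC(c2ccc(OCc3ccccc3)cc2)C1[N+](=O)[O-] | intermediate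
8 | 5,7-bis(benzyloxy)-2-[4-(benzyloxy)phenyl]-3-nitro-2H-chromene (racemic) | [O-][N+](=O)C1=Cc2c(OCc3ccccc3)cc(OCc3ccccc3)cc2OC1c1ccc(OCc2ccccc2)cc1 | intermediate
9 | 5,7-bis(benzyloxy)-2-[4-(benzyloxy)phenyl]-3-nitrochromane (racemic, cis/trans mixture) | [O-][N+](=O)C1Cc2c(OCc3ccccc3)cc(OCc3ccccc3)cc2OC1c1ccc(OCc2ccccc2)cc1 | intermediate
10 | sodium nitronate of 9 | [Na+].[O-][N+]([O-])=C1Cc2c(OCc3ccccc3)cc(OCc3ccccc3)cc2OC1c1ccc(OCc2ccccc2)cc1 | intermediate
11 | 5,7-bis(benzyloxy)-2-[4-(benzyloxy)phenyl]chroman-3-one (racemic) | O=C1Cc2c(OCc3ccccc3)cc(OCc3ccccc3)cc2OC1c1ccc(OCc2ccccc2)cc1 | intermediate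
12 | (2R,3R)-5,7-bis(benzyloxy)-2-[4-(benzyloxy)phenyl]chroman-3-ol | C(c1ccccc1)Oc1ccc([C@H]2Oc3cc(OCc4ccccc4)cc(OCc4ccccc4)c3C[C@H]2O)cc1 | intermediate
13 | (2R,3R,4S)-5,7-bis(benzyloxy)-2-[4-(benzyloxy)phenyl]-4-(2-ethoxyethoxy)chroman-3-ol | C(c1ccccc1)Oc1ccc([C@H]2Oc3cc(OCc4ccccc4)cc(OCc4ccccc4)c3[C@H](OCCOCC)[C@H]2O)cc1 | intermediate
14 | (+)-catechin, (2R,3S)-2-(3,4-dihydroxyphenyl)chromane-3,5,7-triol | O[C@H]1Cc2c(O)cc(O)cc2O[C@@H]1c1ccc(O)c(O)c1 | starting material
15 | (2R,3S)-5,7-bis(benzyloxy)-2-[3,4-bis(benzyloxy)phenyl]chroman-3-ol | O[C@H]1Cc2c(OCc3ccccc3)cc(OCc3ccccc3)cc2O[C@@H]1c1ccc(OCc2ccccc2)c(OCc2ccccc2)c1 | intermediate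
16 | 5,7,4'-tri-O-benzyl-epiafzelechin-(4β→8)-5,7,3',4'-tetra-O-benzylcatechin, upper unit (2R,3R,4R), lower unit (2R,3S) | C(c1ccccc1)Oc1ccc([C@H]2Oc3cc(OCc4ccccc4)cc(OCc4ccccc4)c3[C@H](c3c(OCc4ccccc4)cc(OCc4ccccc4)c4c3O[C@H](c3ccc(OCc5ccccc5)c(OCc5ccccc5)c3)[C@@H](O)C4)[C@H]2O)cc1 | intermediate
17 | gambiriin C, epiafzelechin-(4β→8)-catechin, upper unit (2R,3R,4R), lower unit (2R,3S) | Oc1ccc([C@H]2Oc3cc(O)cc(O)c3[C@H](c3c(O)cc(O)c4c3O[C@H](c3ccc(O)c(O)c3)[C@@H](O)C4)[C@H]2O)cc1 | target

**Step count and risks**

Total steps: 10. Longest linear sequence: 8 steps (steps 1, 3, 4, 5, 6, 7, 9, 10); steps 2 and 8 are side branches.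

Steps most likely to fail:

1. Step 6. What may go wrong: the sense or level of enantioselection at a ketone that has no aryl group directly on the carbonyl may be poor, C2 may racemise more slowly than the ketone is reduced, and cis selectivity may erode. Fallback, from 11 back to 12: reduction of 11 with LiBH(s-Bu)3 in THF at −78 °C, where the bulky hydride attacks anti to the C2 aryl group, should give racemic cis-5,7-bis(benzyloxy)-2-[4-(benzyloxy)phenyl]chroman-3-ol F1. Esterification with (S)-2-methoxy-2-phenylacetic acid (EDC·HCl, DMAP, CH2Cl2) and separation of the two diastereomeric esters by chromatography or crystallisation should give (2R,3R)-5,7-bis(benzyloxy)-2-[4-(benzyloxy)phenyl]chroman-3-yl (S)-2-methoxy-2-phenylacetate F2. Saponification (LiOH, THF/MeOH/H2O) returns 12.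

2. Step 5. What may go wrong: the nitronate may open ring C by β-elimination of the O1 phenoxide (retro-oxa-Michael), reduction may stall at the oxime, and the ketone may enolise and air-oxidise during work-up. Fallback, from 9 back to 11: reduction of the nitro group with NiCl2·6H2O/NaBH4 in MeOH at 0 °C, without free nitronate, should give 5,7-bis(benzyloxy)-2-[4-(benzyloxy)phenyl]chroman-3-amine F3. Oxidative deamination with 3,5-di-tert-butyl-1,2-benzoquinone (MeOH/THF; then aqueous oxalic acid) proceeds by imine formation, prototropic shift and hydrolysis, and should give ketone 11.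

3. Step 3. What may go wrong: addition of the hydrogen-bonded, hindered phenoxide may be slow and reversible, Henry closure onto the electron-rich aldehyde may be sluggish, and the nitrostyrene may polymerise under amine catalysis. Fallback, from 2 back to 11: Petasis-type condensation of 2 with (E)-2-[4-(benzyloxy)phenyl]ethenylboronic acid and catalytic Bn2NH (dioxane, 90 °C), by alkenyl transfer to the iminium carbon, amine elimination and oxa-6π electrocyclisation, should give 5,7-bis(benzyloxy)-2-[4-(benzyloxy)phenyl]-2H-chromene F4. Hydroboration–oxidation (BH3·THF, 0 °C; then NaOH, H2O2), with boron adding to C3 anti to the C2 aryl group, should give racemic 2,3-trans-5,7-bis(benzyloxy)-2-[4-(benzyloxy)phenyl]chroman-3-ol F5. Oxidation with Dess–Martin periodinane (NaHCO3, CH2Cl2) gives ketone 11.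

**Further compounds**

F1 | step 6 | racemic cis-5,7-bis(benzyloxy)-2-[4-(benzyloxy)phenyl]chroman-3-ol (one enantiomer drawn) | O[C@@H]1Cc2c(OCc3ccccc3)cc(OCc3ccccc3)cc2O[C@@H]1c1ccc(OCc2ccccc2)cc1
F2 | step 6 | (2R,3R)-5,7-bis(benzyloxy)-2-[4-(benzyloxy)phenyl]chroman-3-yl (S)-2-methoxy-2-phenylacetate | CO[C@H](C(=O)O[C@@H]1Cc2c(OCc3ccccc3)cc(OCc3ccccc3)cc2O[C@@H]1c1ccc(OCc2ccccc2)cc1)c1ccccc1
F3 | step 5 | 5,7-bis(benzyloxy)-2-[4-(benzyloxy)phenyl]chroman-3-amine (racemic, cis/trans mixture) | NC1Cc2c(OCc3ccccc3)cc(OCc3ccccc3)cc2OC1c1ccc(OCc2ccccc2)cc1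
F4 | step 3 | 5,7-bis(benzyloxy)-2-[4-(benzyloxy)phenyl]-2H-chromene (racemic) | C1(c2ccc(OCc3ccccc3)cc2)Oc2cc(OCc3ccccc3)cc(OCc3ccccc3)c2C=C1
F5 | step 3 | racemic 2,3-trans-5,7-bis(benzyloxy)-2-[4-(benzyloxy)phenyl]chroman-3-ol (one enantiomer drawn) | O[C@H]1Cc2c(OCc3ccccc3)cc(OCc3ccccc3)cc2O[C@@H]1c1ccc(OCc2ccccc2)cc1
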